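**Strategy.** The cyclohexene ring (C5–C10, eudesmanolide numbering) is disconnected at the tetrasubstituted C10=C5 alkene and at the C6–C7 bond, a formal [4+2] union. C5 and C6 are the α- and carbonyl carbons of a citronellal-derived aldehyde (as enol silane 6); C7–C10 belong to butenolide ketone 17. In one flask, Mukaiyama aldol condensation joins C5 to the C10 ketone, then indium converts the 3-(bromomethyl)butenolide into an allyl metal whose C7 adds to the C6 aldehyde, closing the ring and setting C6 and C7. The step exploits the allylic alcohol C10=C5–C6–O and the homoallylic relation of C6–O to the exocyclic C11=C13 methylene of the cis-fused lactone ring.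

Key step: step 12

Assumption: atom labels follow eudesmanolide numbering (ring C5–C10; lactone O on C8, carbonyl C12, exocyclic methylene C13 on C11; hydroxymethyl C14 on C10; side chain C4 to C1); TBDPS = tert-butyldiphenylsilyl.

**Step 1**
Reactants: 1 (R)-citronellal
Product: 2 (R)-8,8-dimethoxy-2,6-dimethyloct-2-ene
Conditions: HC(OMe)3, PPTS (cat.), MeOH, rt
Reagents that add atoms: trimethyl orthoformate, COC(OC)OC
Why: Acid-catalysed acetalisation masks the aldehyde (future C6) before the alkene is cleaved; the C4 stereocentre is β to the carbonyl and is not touched.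

**Step 2**
Reactants: 2 (R)-8,8-dimethoxy-2,6-dimethyloct-2-ene
Product: 3 (R)-6,6-dimethoxy-4-methylhexan-1-ol
Conditions: O3, CH2Cl2/MeOH, −78 °C; then NaBH4, −78 → 0 °C
Reagents that add atoms: ozone, [O-][O+]=O
Why: Ozonolysis with reductive borohydride work-up turns the isopropylidene end into the primary alcohol that becomes C1–OH, while the acetal is inert.

**Step 3**
Reactants: 3 (R)-6,6-dimethoxy-4-methylhexan-1-ol
Product: 4 (R)-tert-butyl[(6,6-dimethoxy-4-methylhexyl)oxy]diphenylsilane
Conditions: TBDPSCl, imidazole, DMF, rt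
Reagents that add atoms: tert-butyl(chloro)diphenylsilane, CC(C)(C)[Si](Cl)(c1ccccc1)c1ccccc1
Why: Silylation of the primary alcohol gives an ether that should survive the Lewis-acidic and aqueous acidic conditions of the key step.

**Step 4**
Reactants: 4 (R)-tert-butyl[(6,6-dimethoxy-4-methylhexyl)oxy]diphenylsilane
Product: 5 (R)-6-[(tert-butyldiphenylsilyl)oxy]-3-methylhexanal
Conditions: PPTS, acetone/H2O, 60 °C
Reagents that add atoms: water, O
Why: Mild acetal hydrolysis releases the aldehyde without cleaving the TBDPS ether.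

**Step 5**
Reactants: 5 (R)-6-[(tert-butyldiphenylsilyl)oxy]-3-methylhexanal
Product: 6 trimethylsilyl enol ether of 5 (E/Z mixture)
Conditions: TMSCl, Et3N, DMF, 80 °C
Reagents that add atoms: chlorotrimethylsilane, C[Si](C)(C)Cl
Why: Thermodynamic silyl enol ether formation from the aldehyde makes C5 nucleophilic; the enol ether geometry is irrelevant because C5 becomes sp2 in the key step.

**Step 6**
Reactants: 7 2-bromoprop-2-en-1-ol
Product: 8 [(2-bromoprop-2-en-1-yl)oxy](tert-butyl)diphenylsilane
Conditions: TBDPSCl, imidazole, CH2Cl2, rt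
Reagents that add atoms: tert-butyl(chloro)diphenylsilane, CC(C)(C)[Si](Cl)(c1ccccc1)c1ccccc1
Why: Silylation protects the future C14–OH with a bulky group that resists oxygen-to-carbon silyl migration in the next step.

**Step 7**
Reactants: 8 [(2-bromoprop-2-en-1-yl)oxy](tert-butyl)diphenylsilane, 9 (R)-epichlorohydrin
Product: 11 (R)-5-{[(tert-butyldiphenylsilyl)oxy]methyl}-1-chlorohex-5-en-2-ol, via alkenyllithium 10 (not isolated)
Conditions: t-BuLi (2 equiv), Et2O, −78 °C; then BF3·OEt2, 9, −78 °C
Reagents that add atoms: none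
Why: Bromine–lithium exchange gives alkenyllithium 10, which opens the BF3-activated epoxide at its unsubstituted carbon (SN2, forming C9–C10) and leaves the carbinol stereocentre (future C8) unchanged.

**Step 8**
Reactants: 11 (R)-5-{[(tert-butyldiphenylsilyl)oxy]methyl}-1-chlorohex-5-en-2-ol
Product: 13 (R)-5-{[(tert-butyldiphenylsilyl)oxy]methyl}hexa-1,5-dien-3-ol, via epoxide 12 (not isolated)
Conditions: Me3S+ I− (4 equiv), n-BuLi (4 equiv), THF, −10 °C → rt
Reagents that add atoms: trimethylsulfonium iodide, C[S+](C)C.[I-]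
Why: The alkoxide closes to terminal epoxide 12, which dimethylsulfonium methylide (Corey–Chaykovsky reagent) opens at CH2 and then eliminates dimethyl sulfide to give the one-carbon-homologated allylic alcohol; C8 is a spectator.

**Step 9**
Reactants: 13 (R)-5-{[(tert-butyldiphenylsilyl)oxy]methyl}hexa-1,5-dien-3-ol, 14 2-(bromomethyl)acrylic acid
Product: 15 (R)-5-{[(tert-butyldiphenylsilyl)oxy]methyl}hexa-1,5-dien-3-yl 2-(bromomethyl)acrylate
Conditions: DCC, DMAP (cat.), CH2Cl2, 0 °C
Reagents that add atoms: none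
Why: Steglich esterification at low temperature acylates the secondary allylic alcohol with retention at C8 and brings in C11, C12 and C13.

**Step 10**
Reactants: 15 (R)-5-{[(tert-butyldiphenylsilyl)oxy]methyl}hexa-1,5-dien-3-yl 2-(bromomethyl)acrylate
Product: 16 (R)-3-(bromomethyl)-5-(2-{[(tert-butyldiphenylsilyl)oxy]methyl}prop-2-en-1-yl)furan-2(5H)-one
Conditions: second-generation Grubbs catalyst RuCl2(=CHPh)(PCy3)(H2IMes) (10 mol%), toluene, 80 °C
Reagents that add atoms: none
Why: Ring-closing metathesis between the acrylate and the vinyl group gives the butenolide (C7=C11); the 1,1-disubstituted side-chain alkene stays out because its closure would need a tetrasubstituted alkene.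

**Step 11**
Reactants: 16 (R)-3-(bromomethyl)-5-(2-{[(tert-butyldiphenylsilyl)oxy]methyl}prop-2-en-1-yl)furan-2(5H)-one
Product: 17 (R)-3-(bromomethyl)-5-{3-[(tert-butyldiphenylsilyl)oxy]-2-oxopropyl}furan-2(5H)-one
Conditions: O3, CH2Cl2, −78 °C; then Me2S, −78 → 0 °C
Reagents that add atoms: ozone, [O-][O+]=O
Why: Ozone cleaves the electron-rich 1,1-disubstituted alkene much faster than the electron-poor butenolide alkene, unveiling the C10 ketone under neutral conditions that spare the base-sensitive β-acyloxy ketone.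

**Step 12**
Reactants: 17 (R)-3-(bromomethyl)-5-{3-[(tert-butyldiphenylsilyl)oxy]-2-oxopropyl}furan-2(5H)-one, 6 trimethylsilyl enol ether of 5
Product: 20 cis-fused 6-hydroxy α-methylene lactone (bis-TBDPS ether), via aldol adduct 18 (not isolated), via E-enal 19 (not isolated)
Conditions: TiCl4, CH2Cl2, −78 → 0 °C; then THF, sat. aq. NH4Cl, indium powder, rt
Reagents that add atoms: none
Why: TiCl4 activates the C10 ketone of 17 for Mukaiyama aldol addition of the enol silane carbon C5 of 6, and the titanium aldolate 18 eliminates on warming to the conjugated tetrasubstituted enal 19 (new C10=C5), whose geometry should equilibrate under the Lewis-acidic conditions as β,β-disubstituted enals do; indium then inserts into the allylic C13–Br bond and the allylindium adds through C7 (SE2') to the C6 aldehyde, moving the double bond to C11=C13. The closest known reactions are the Mukaiyama aldol condensation with α-oxygenated ketones and the indium- or zinc-mediated Barbier allylation of aldehydes with 3-(bromomethyl)furan-2(5H)-ones. The six-membered carbocycle is closed by 6-exo-trig attack of C7 on the aldehyde carbon C6. C7 is set by the C8 stereocentre, because the C9–C10=C5 tether can deliver the aldehyde only to the butenolide face that carries C9 (cis ring fusion); C6 is set by a chair Zimmerman–Traxler transition state in which indium bridges the carbonyl oxygen and C13, where the ring-locked E-type allyl unit (C8 trans to C13) gives the anti adduct, that is 6-OH trans to the C7–C11 bond. The step needs the E enal (formyl cis to C9), the only isomer that can cyclise and the one the β-branched C9 arm should favour at equilibrium, and it needs 1,2-addition to the aldehyde only, which the carbonyl-selective allylindium secures over the lactone.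

**Step 13**
Reactants: 20 cis-fused 6-hydroxy α-methylene lactone (bis-TBDPS ether), 21 angelic acid
Product: 23 6-O-angeloyl bis-TBDPS ether, via mixed anhydride 22 (not isolated)
Conditions: 21, 2,4,6-trichlorobenzoyl chloride, Et3N, toluene, rt; then 20, 80 °C
Reagents that add atoms: none
Why: Yamaguchi-type mixed-anhydride acylation without a nucleophilic catalyst esterifies the hindered allylic C6–OH with retention and should keep the Z geometry of the angeloyl group.

**Step 14**
Reactants: 23 6-O-angeloyl bis-TBDPS ether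
Product: 24 CNP0106570.2 (target)
Conditions: HF·pyridine, pyridine/THF, 0 °C → rt
Reagents that add atoms: none
Why: Buffered fluoride cleaves both primary silyl ethers (C1 and C14) under conditions that the angelate and the α-methylene lactone tolerate.

**Compound list**

1 | (R)-citronellal, (3R)-3,7-dimethyloct-6-enal | O=CC[C@H](C)CCC=C(C)C | starting material
2 | (R)-8,8-dimethoxy-2,6-dimethyloct-2-ene | COC(OC)C[C@H](C)CCC=C(C)C | intermediate
3 | (R)-6,6-dimethoxy-4-methylhexan-1-ol | COC(OC)C[C@H](C)CCCO | intermediate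
4 | (R)-tert-butyl[(6,6-dimethoxy-4-methylhexyl)oxy]diphenylsilane | COC(OC)C[C@H](C)CCCO[Si](c1ccccc1)(c1ccccc1)C(C)(C)C | intermediate
5 | (R)-6-[(tert-butyldiphenylsilyl)oxy]-3-methylhexanal | O=CC[C@H](C)CCCO[Si](c1ccccc1)(c1ccccc1)C(C)(C)C | intermediate
6 | (4R)-tert-butyl{[4-methyl-6-(trimethylsilyloxy)hex-5-en-1-yl]oxy}diphenylsilane, E/Z mixture | C[Si](C)(C)OC=C[C@H](C)CCCO[Si](c1ccccc1)(c1ccccc1)C(C)(C)C | intermediate
7 | 2-bromoprop-2-en-1-ol | OCC(Br)=C | starting material
8 | [(2-bromoprop-2-en-1-yl)oxy](tert-butyl)diphenylsilane | C=C(Br)CO[Si](c1ccccc1)(c1ccccc1)C(C)(C)C | intermediate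
9 | (R)-epichlorohydrin | ClC[C@H]1CO1 | starting material
10 | {3-[(tert-butyldiphenylsilyl)oxy]prop-1-en-2-yl}lithium | [Li]C(=C)CO[Si](c1ccccc1)(c1ccccc1)C(C)(C)C | intermediate
11 | (R)-5-{[(tert-butyldiphenylsilyl)oxy]methyl}-1-chlorohex-5-en-2-ol | ClC[C@H](O)CC(=C)CO[Si](c1ccccc1)(c1ccccc1)C(C)(C)C | intermediate
12 | (R)-tert-butyl{[2-(oxiran-2-ylmethyl)prop-2-en-1-yl]oxy}diphenylsilane | C1O[C@@H]1CC(=C)CO[Si](c1ccccc1)(c1ccccc1)C(C)(C)C | intermediate
13 | (R)-5-{[(tert-butyldiphenylsilyl)oxy]methyl}hexa-1,5-dien-3-ol | C=C[C@H](O)CC(=C)CO[Si](c1ccccc1)(c1ccccc1)C(C)(C)C | intermediate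
14 | 2-(bromomethyl)acrylic acid | OC(=O)C(=C)CBr | starting material
15 | (R)-5-{[(tert-butyldiphenylsilyl)oxy]methyl}hexa-1,5-dien-3-yl 2-(bromomethyl)acrylate | C=C[C@@H](CC(=C)CO[Si](c1ccccc1)(c1ccccc1)C(C)(C)C)OC(=O)C(=C)CBr | intermediate
16 | (R)-3-(bromomethyl)-5-(2-{[(tert-butyldiphenylsilyl)oxy]methyl}prop-2-en-1-yl)furan-2(5H)-one | BrCC1=C[C@@H](CC(=C)CO[Si](c2ccccc2)(c2ccccc2)C(C)(C)C)OC1=O | intermediate
17 | (R)-3-(bromomethyl)-5-{3-[(tert-butyldiphenylsilyl)oxy]-2-oxopropyl}furan-2(5H)-one | BrCC1=C[C@@H](CC(=O)CO[Si](c2ccccc2)(c2ccccc2)C(C)(C)C)OC1=O | intermediate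
18 | aldol adduct, 4-[(2R)-4-(bromomethyl)-5-oxo-2,5-dihydrofuran-2-yl]-3-hydroxy-3-{[(tert-butyldiphenylsilyl)oxy]methyl}-2-{(2R)-5-[(tert-butyldiphenylsilyl)oxy]pentan-2-yl}butanal, diastereomer mixture at C2 and C3, present in the flask as its titanium alkoxide | O=CC([C@H](C)CCCO[Si](c1ccccc1)(c1ccccc1)C(C)(C)C)C(O)(CO[Si](c1ccccc1)(c1ccccc1)C(C)(C)C)C[C@H]1OC(=O)C(CBr)=C1 | intermediate
19 | (2E)-4-[(2R)-4-(bromomethyl)-5-oxo-2,5-dihydrofuran-2-yl]-3-{[(tert-butyldiphenylsilyl)oxy]methyl}-2-{(2R)-5-[(tert-butyldiphenylsilyl)oxy]pentan-2-yl}but-2-enal (formyl cis to the butenolide arm) | O=C/C(=C(/CO[Si](c1ccccc1)(c1ccccc1)C(C)(C)C)C[C@H]1OC(=O)C(CBr)=C1)[C@H](C)CCCO[Si](c1ccccc1)(c1ccccc1)C(C)(C)C | intermediate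
20 | (3aS,4S,7aR)-4-hydroxy-6-{[(tert-butyldiphenylsilyl)oxy]methyl}-5-{(2R)-5-[(tert-butyldiphenylsilyl)oxy]pentan-2-yl}-3-methylidene-3a,4,7,7a-tetrahydro-1-benzofuran-2(3H)-one; cis-fused lactone, 4-OH trans to the C3a–C3 bond; same spatial arrangement as 24, the C3a descriptor differs only through CIP priorities | C=C1C(=O)O[C@@H]2CC(CO[Si](c3ccccc3)(c3ccccc3)C(C)(C)C)=C([C@H](C)CCCO[Si](c3ccccc3)(c3ccccc3)C(C)(C)C)[C@@H](O)[C@H]12 | intermediate
21 | angelic acid, (Z)-2-methylbut-2-enoic acid | C/C=C(/C)C(=O)O | starting material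
22 | (Z)-2-methylbut-2-enoic 2,4,6-trichlorobenzoic anhydride | C/C=C(/C)C(=O)OC(=O)c1c(Cl)cc(Cl)cc1Cl | intermediate
23 | (3aR,4S,7aR)-6-{[(tert-butyldiphenylsilyl)oxy]methyl}-5-{(2R)-5-[(tert-butyldiphenylsilyl)oxy]pentan-2-yl}-3-methylidene-2-oxo-2,3,3a,4,7,7a-hexahydro-1-benzofuran-4-yl (Z)-2-methylbut-2-enoate | C=C1C(=O)O[C@@H]2CC(CO[Si](c3ccccc3)(c3ccccc3)C(C)(C)C)=C([C@H](C)CCCO[Si](c3ccccc3)(c3ccccc3)C(C)(C)C)[C@@H](OC(=O)/C(C)=C\C)[C@H]12 | intermediate
24 | CNP0106570.2, (3aR,4S,7aR)-6-(hydroxymethyl)-5-[(2R)-5-hydroxypentan-2-yl]-3-methylidene-2-oxo-2,3,3a,4,7,7a-hexahydro-1-benzofuran-4-yl (Z)-2-methylbut-2-enoate | C=C1C(=O)O[C@@H]2CC(CO)=C([C@H](C)CCCO)[C@@H](OC(=O)/C(C)=C\C)[C@H]12 | target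

**Step count.** Total: 14 steps. Longest linear sequence: 9 steps (steps 6 to 14, from 7).

**Steps most likely to fail**

1. Step 12. Several processes can go wrong:
   - The aldol addition to the hindered α-silyloxy ketone may stall or revert on warming.
   - The enol silane may instead displace the allylic bromide (SN2').
   - The enal may settle in the Z geometry, which cannot cyclise and is lost to intermolecular allylation.

   Fallback: the two bonds are made in separate flasks and the alkene geometry is corrected in between. Setting out from 17, ketalisation (HC(OMe)3, PPTS, MeOH) should give the dimethyl ketal F1. TMSOTf-catalysed Mukaiyama addition of 6 to the ketal-derived oxocarbenium ion (CH2Cl2, −78 °C) should give the β-methoxy aldehyde F2. TsOH in benzene should eliminate methanol to the enal 19, now isolated, together with the Z-enal F3; F3 is separated and re-equilibrated under the same acid conditions. Pure 19 is then closed with CrCl2 in THF (Nozaki–Hiyama–Kishi allylation through a closed transition state), and the route is rejoined at 20.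

2. Step 13. Heating may isomerise the angeloyl unit to the tigloyl ester, and acylation of the hindered allylic alcohol may be slow. Fallback: the Z alkene is built on the ester instead of being carried in. Setting out from 20, Steglich esterification with 2-[bis(2,2,2-trifluoroethoxy)phosphoryl]propanoic acid (DCC, DMAP cat., CH2Cl2) should give the phosphonate ester F4. Still–Gennari olefination with acetaldehyde (KHMDS, 18-crown-6, THF, −78 °C) should then give the Z-configured ester, and the route is rejoined at 23.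

3. Step 10. Initiation at the electron-poor 1,1-disubstituted acrylate may be slow, and the allylic bromide may decompose the ruthenium alkylidene. Fallback: the bromide is introduced after ring closure. Setting out from 13, esterification with 2-{[(4-methoxybenzyl)oxy]methyl}acrylic acid (DCC, DMAP cat.) should give the PMB-protected acrylate F5. Ring-closing metathesis should give the PMB-protected butenolide F6. DDQ (CH2Cl2/H2O) should release the hydroxymethyl butenolide F7, and Appel bromination (CBr4, PPh3, CH2Cl2, 0 °C) rejoins the route at 16.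

**Further compounds**

F1 | step 12 | (R)-3-(bromomethyl)-5-{3-[(tert-butyldiphenylsilyl)oxy]-2,2-dimethoxypropyl}furan-2(5H)-one | BrCC1=C[C@@H](CC(OC)(OC)CO[Si](c2ccccc2)(c2ccccc2)C(C)(C)C)OC1=O
F2 | step 12 | β-methoxy aldehyde, 3-methoxy analogue of 18 (diastereomer mixture) | O=CC([C@H](C)CCCO[Si](c1ccccc1)(c1ccccc1)C(C)(C)C)C(OC)(CO[Si](c1ccccc1)(c1ccccc1)C(C)(C)C)C[C@H]1OC(=O)C(CBr)=C1
F3 | step 12 | (2Z)-isomer of enal 19 (formyl cis to the silyloxymethyl arm) | O=C/C(=C(\CO[Si](c1ccccc1)(c1ccccc1)C(C)(C)C)C[C@H]1OC(=O)C(CBr)=C1)[C@H](C)CCCO[Si](c1ccccc1)(c1ccccc1)C(C)(C)C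
F4 | step 13 | 2-[bis(2,2,2-trifluoroethoxy)phosphoryl]propanoate ester of 20 | C=C1C(=O)O[C@@H]2CC(CO[Si](c3ccccc3)(c3ccccc3)C(C)(C)C)=C([C@H](C)CCCO[Si](c3ccccc3)(c3ccccc3)C(C)(C)C)[C@@H](OC(=O)C(C)P(=O)(OCC(F)(F)F)OCC(F)(F)F)[C@H]12
F5 | step 10 | (R)-5-{[(tert-butyldiphenylsilyl)oxy]methyl}hexa-1,5-dien-3-yl 2-{[(4-methoxybenzyl)oxy]methyl}acrylate | C=C[C@@H](CC(=C)CO[Si](c1ccccc1)(c1ccccc1)C(C)(C)C)OC(=O)C(=C)COCc1ccc(OC)cc1
F6 | step 10 | (R)-5-(2-{[(tert-butyldiphenylsilyl)oxy]methyl}prop-2-en-1-yl)-3-{[(4-methoxybenzyl)oxy]methyl}furan-2(5H)-one | COc1ccc(COCC2=C[C@@H](CC(=C)CO[Si](c3ccccc3)(c3ccccc3)C(C)(C)C)OC2=O)cc1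
F7 | step 10 | (R)-5-(2-{[(tert-butyldiphenylsilyl)oxy]methyl}prop-2-en-1-yl)-3-(hydroxymethyl)furan-2(5H)-one | OCC1=C[C@@H](CC(=C)CO[Si](c2ccccc2)(c2ccccc2)C(C)(C)C)OC1=O
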